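The six-membered ring is numbered C1 (ketone), C2 (methyl-bearing epoxide carbon), C3 (epoxide CH), C4 (CH2), C5 (carbon with the side chain), C6 (carbon with the senecioate). End game: ketone from a C1 alcohol, oxirane by hydroxyl-directed epoxidation of a C2=C3 cyclohexenol that already carries both esters.
The side chain is cut between its C(=CH2) carbon and its carbinol carbon (Nozaki–Hiyama–Kishi coupling of an enol triflate with 4-methylpent-3-enal); the angelate is put on directly afterwards.
The cyclohexenol with trans C1–O/C6–O comes from a 5-methyl-7-oxanorbornene by rhodium-catalysed anti-SN2′ opening with 4-methoxybenzyl alcohol; the strained bridge breaks at C3 and its oxygen stays on C6, where it later carries the senecioate.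
Key disconnection: the carbocycle is closed in one step by a catalytic enantioselective Diels–Alder reaction of 3-methylfuran with an acrylimide, which forms C3–C4 and C5–C6. This works because C3–C2(CH3)–C1–C6 carries oxygen on both end carbons (epoxide O on C3, ester O on C6) and methyl on C2, which is C2–C3(CH3)–C4–C5 of 3-methylfuran with the furan oxygen as a temporary bridge; the trans relation of C6–O to the C5 side chain is what the endo adduct gives.
Order of rings: carbocycle with temporary oxygen bridge (step 1), bridge opened (step 5), oxirane last (step 11).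

Key step: step 1

Remark: the facial sense of the two ligand-controlled steps (copper–bis(oxazoline) in step 1, chromium–sulfonamide in step 8) is assigned by analogy with simpler substrates; should either prove opposite here, the mirror-image ligand is used and nothing else changes.

Step 1
Reactants: 1 3-methylfuran; 2 3-acryloyl-1,3-oxazolidin-2-one
Product: 3 3-[(1R,2R,4R)-5-methyl-7-oxabicyclo[2.2.1]hept-5-ene-2-carbonyl]-1,3-oxazolidin-2-one (endo adduct)
Conditions: [Cu((R,R)-t-Bu-box)](SbF6)2 (10 mol %; t-Bu-box = 2,2′-(propane-2,2-diyl)bis[(4R)-4-tert-butyl-4,5-dihydro-1,3-oxazole]), CH2Cl2, −78 °C; endo isomer separated below 0 °C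
Reagents that add atoms: none
Why: The acrylimide chelates the cationic divalent copper centre through both carbonyl groups in its s-cis form, which lowers its LUMO, and 3-methylfuran then adds in a concerted but asynchronous [4+2] cycloaddition; the closest known reaction type is the copper–bis(oxazoline)-catalysed Diels–Alder reaction of furan itself with this imide. The six-membered carbocycle is closed by suprafacial bonding of the two furan α-carbons to the two alkene carbons, the bond between furan C2 (future C3) and the CH2 terminus of the dienophile (future C4) being formed together with the bond between furan C5 (future C6) and the α-carbon (future C5). The stereocentre α to the carbonyl is set by the ligand, whose tert-butyl group blocks one face of the planar chelate, and the two bridgehead centres follow from the suprafacial addition and the endo position of the imide, which is the origin of the later trans relation between the C6 oxygen and the C5 side chain. The step needs regioselectivity for the 5-methyl adduct, endo selectivity and face selectivity: the methyl group makes C2 the more nucleophilic end of the furan so that it bonds to the electrophilic β-carbon of the Lewis-acid-bound imide, the carbonyl group lying under the diene gives the endo adduct as the kinetic product, and the catalyst controls the face. The reaction is run and worked up cold because furan cycloadditions are reversible and warming would erode both the endo preference and the enantiomeric purity.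

Step 2
Reactants: 3 3-[(1R,2R,4R)-5-methyl-7-oxabicyclo[2.2.1]hept-5-ene-2-carbonyl]-1,3-oxazolidin-2-one
Product: 4 (1R,2R,4R)-N-methoxy-N,5-dimethyl-7-oxabicyclo[2.2.1]hept-5-ene-2-carboxamide
Conditions: MeNH(OMe)·HCl, AlMe3, CH2Cl2, −10 → 0 °C
Reagents that add atoms: N,O-dimethylhydroxylamine hydrochloride, Cl.CNOC
Why: Weinreb amide formation with the aluminium amide made from AlMe3 and the amine salt should cleave only the exocyclic imide carbonyl at 0 °C under non-basic conditions, so that neither the α-stereocentre nor the heat- and base-sensitive oxygen bridge is disturbed.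

Step 3
Reactants: 4 (1R,2R,4R)-N-methoxy-N,5-dimethyl-7-oxabicyclo[2.2.1]hept-5-ene-2-carboxamide
Product: 5 1-[(1R,2R,4R)-5-methyl-7-oxabicyclo[2.2.1]hept-5-en-2-yl]ethan-1-one
Conditions: MeMgBr, THF, −78 → 0 °C
Reagents that add atoms: methylmagnesium bromide, C[Mg]Br
Why: Weinreb ketone synthesis, in which the Grignard reagent adds once to give a chelated tetrahedral magnesium intermediate that collapses to the methyl ketone only on work-up, and the low temperature should prevent enolisation at the ring carbon, which would open the oxygen bridge by β-elimination.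

Step 4
Reactants: 5 1-[(1R,2R,4R)-5-methyl-7-oxabicyclo[2.2.1]hept-5-en-2-yl]ethan-1-one
Product: 7 1-[(1R,2R,4R)-5-methyl-7-oxabicyclo[2.2.1]hept-5-en-2-yl]ethenyl trifluoromethanesulfonate, via potassium enolate 6 (not isolated)
Conditions: KHMDS, THF, −78 °C; then PhNTf2, −78 °C
Reagents that add atoms: N-phenylbis(trifluoromethanesulfonimide), O=S(=O)(N(c1ccccc1)S(=O)(=O)C(F)(F)F)C(F)(F)F
Why: Enol triflate formation, in which kinetic deprotonation by the hindered amide base at −78 °C should occur at the methyl group and not at the ring methine, and O-sulfonylation of the potassium enolate gives the 1,1-disubstituted enol triflate without a new stereocentre.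

Step 5
Reactants: 7 1-[(1R,2R,4R)-5-methyl-7-oxabicyclo[2.2.1]hept-5-en-2-yl]ethenyl trifluoromethanesulfonate
Product: 8 1-[(1R,5S,6S)-6-hydroxy-5-[(4-methoxyphenyl)methoxy]-4-methylcyclohex-3-en-1-yl]ethenyl trifluoromethanesulfonate
Conditions: [Rh(cod)Cl]2 (5 mol %), 1,1′-bis(diphenylphosphino)ferrocene (10 mol %), AgOSO2CF3 (10 mol %), 4-methoxybenzyl alcohol (5 equiv), THF, 60 °C
Reagents that add atoms: 4-methoxybenzyl alcohol, COc1ccc(CO)cc1
Why: Rhodium-catalysed anti-SN2′ ring opening of an oxabicyclic alkene by an alcohol, in which the cationic monovalent rhodium–diphosphine complex binds the exo face and activates the strained allylic C–O bond, and the alcohol should attack the unsubstituted alkene carbon from the endo face while the bridge C–O bond next to the methyl-bearing carbon breaks, which sets the new C1 ether centre trans to the retained C6 hydroxyl and places the double bond at C2=C3.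

Step 6
Reactants: 8 1-[(1R,5S,6S)-6-hydroxy-5-[(4-methoxyphenyl)methoxy]-4-methylcyclohex-3-en-1-yl]ethenyl trifluoromethanesulfonate
Product: 9 (1S,2S,6R)-2-[(4-methoxyphenyl)methoxy]-3-methyl-6-{1-[(trifluoromethanesulfonyl)oxy]ethenyl}cyclohex-3-en-1-yl 3-methylbut-2-enoate
Conditions: 3-methylbut-2-enoyl chloride, pyridine, DMAP (cat.), CH2Cl2, 0 °C → rt
Reagents that add atoms: 3-methylbut-2-enoyl chloride, CC(C)=CC(=O)Cl
Why: DMAP-catalysed esterification of the secondary alcohol installs the senecioate on the oxygen that came from the furan, with retention at C6 because the C–O bond is not touched, and the weak base should keep the acyl group from deconjugating.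

Step 7
Reactants: 10 4-methylpent-3-en-1-ol
Product: 11 4-methylpent-3-enal
Conditions: PhI(OAc)2, TEMPO (10 mol %), CH2Cl2, rt; used at once as a solution
Reagents that add atoms: none
Why: Oxoammonium-mediated (TEMPO) oxidation of the primary alcohol stops at the aldehyde under nearly neutral conditions, which should keep the β,γ-double bond out of conjugation as long as the aldehyde is used at once.

Step 8
Reactants: 9 (1S,2S,6R)-2-[(4-methoxyphenyl)methoxy]-3-methyl-6-{1-[(trifluoromethanesulfonyl)oxy]ethenyl}cyclohex-3-en-1-yl 3-methylbut-2-enoate; 11 4-methylpent-3-enal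
Product: 12 (1S,2S,6S)-6-[(3S)-3-hydroxy-6-methylhepta-1,5-dien-2-yl]-2-[(4-methoxyphenyl)methoxy]-3-methylcyclohex-3-en-1-yl 3-methylbut-2-enoate
Conditions: CrCl2 (4 equiv), NiCl2 (2 mol %), N-{2-[(4R)-4-isopropyl-4,5-dihydro-1,3-oxazol-2-yl]-6-methylphenyl}methanesulfonamide (chiral ligand, see remark), Et3N, THF, rt
Reagents that add atoms: none
Why: Nozaki–Hiyama–Kishi coupling, in which nickel-catalysed activation of the enol triflate and transmetalation give an alkenylchromium species that adds to the aldehyde only (esters, ether and alkenes are inert), and the chiral sulfonamide on chromium should direct the addition to the Re face of 11 to set the 3S carbinol centre of the side chain.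

Step 9
Reactants: 12 (1S,2S,6S)-6-[(3S)-3-hydroxy-6-methylhepta-1,5-dien-2-yl]-2-[(4-methoxyphenyl)methoxy]-3-methylcyclohex-3-en-1-yl 3-methylbut-2-enoate
Product: 14 (1S,2S,6S)-2-[(4-methoxyphenyl)methoxy]-3-methyl-6-{(3S)-6-methyl-3-[(2Z)-2-methylbut-2-enoyloxy]hepta-1,5-dien-2-yl}cyclohex-3-en-1-yl 3-methylbut-2-enoate, via lithium alkoxide 13 (not isolated)
Conditions: LiHMDS, THF, −78 °C; then angelic anhydride, −78 → 0 °C
Reagents that add atoms: angelic anhydride [(2Z)-2-methylbut-2-enoic anhydride], C/C=C(/C)C(=O)OC(=O)/C(C)=C\C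
Why: Esterification by O-acylation of the preformed lithium alkoxide at low temperature, without nucleophilic catalyst or acid chloride, should give the angelate with retention at the carbinol carbon and without Z-to-E isomerisation to the tiglate.

Step 10
Reactants: 14 (1S,2S,6S)-2-[(4-methoxyphenyl)methoxy]-3-methyl-6-{(3S)-6-methyl-3-[(2Z)-2-methylbut-2-enoyloxy]hepta-1,5-dien-2-yl}cyclohex-3-en-1-yl 3-methylbut-2-enoate
Product: 15 (1S,2S,6S)-2-hydroxy-3-methyl-6-{(3S)-6-methyl-3-[(2Z)-2-methylbut-2-enoyloxy]hepta-1,5-dien-2-yl}cyclohex-3-en-1-yl 3-methylbut-2-enoate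
Conditions: DDQ, CH2Cl2/pH 7 phosphate buffer, 0 °C
Reagents that add atoms: none
Why: Oxidative cleavage of the 4-methoxybenzyl ether by DDQ (hydride abstraction from the electron-rich benzylic position, then hydrolysis of the oxocarbenium ion) should free the C1 allylic alcohol without touching the esters or the alkenes and without change at C1.

Step 11
Reactants: 15 (1S,2S,6S)-2-hydroxy-3-methyl-6-{(3S)-6-methyl-3-[(2Z)-2-methylbut-2-enoyloxy]hepta-1,5-dien-2-yl}cyclohex-3-en-1-yl 3-methylbut-2-enoate
Product: 16 (1R,2R,3S,4S,6S)-2-hydroxy-1-methyl-4-{(3S)-6-methyl-3-[(2Z)-2-methylbut-2-enoyloxy]hepta-1,5-dien-2-yl}-7-oxabicyclo[4.1.0]heptan-3-yl 3-methylbut-2-enoate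
Conditions: VO(acac)2 (5 mol %), t-BuOOH (decane solution), CH2Cl2, 0 °C → rt
Reagents that add atoms: tert-butyl hydroperoxide, CC(C)(C)OO
Why: Vanadium-catalysed hydroxyl-directed epoxidation, in which the allylic C1 alkoxide bound to vanadium delivers the peroxide oxygen to the C2=C3 alkene on its own face only, so that the other alkenes are left and both oxirane centres are set cis to the C1 hydroxyl, that is cis to the C5 side chain and trans to the C6 senecioate as in the target.

Step 12
Reactants: 16 (1R,2R,3S,4S,6S)-2-hydroxy-1-methyl-4-{(3S)-6-methyl-3-[(2Z)-2-methylbut-2-enoyloxy]hepta-1,5-dien-2-yl}-7-oxabicyclo[4.1.0]heptan-3-yl 3-methylbut-2-enoate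
Product: 17 (1S,3S,4S,6S)-1-methyl-4-{(3S)-6-methyl-3-[(2Z)-2-methylbut-2-enoyloxy]hepta-1,5-dien-2-yl}-2-oxo-7-oxabicyclo[4.1.0]heptan-3-yl 3-methylbut-2-enoate (CNP0333561.1)
Conditions: Dess–Martin periodinane, NaHCO3, CH2Cl2, 0 °C → rt
Reagents that add atoms: none
Why: Dess–Martin oxidation of the secondary alcohol to the ketone under buffered, non-basic conditions should leave the oxirane, the two unsaturated esters and the epimerisable C6 centre unchanged, and it removes the auxiliary C1 stereocentre.

Compound list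
1 | 3-methylfuran | Cc1ccoc1 | starting material
2 | 3-acryloyl-1,3-oxazolidin-2-one | C=CC(=O)N1CCOC1=O | starting material
3 | 3-[(1R,2R,4R)-5-methyl-7-oxabicyclo[2.2.1]hept-5-ene-2-carbonyl]-1,3-oxazolidin-2-one (endo) | O=C(N1CCOC1=O)[C@@H]2C[C@@H]3C(C)=C[C@H]2O3 | intermediate
4 | (1R,2R,4R)-N-methoxy-N,5-dimethyl-7-oxabicyclo[2.2.1]hept-5-ene-2-carboxamide | CON(C)C(=O)[C@@H]1C[C@@H]2C(C)=C[C@H]1O2 | intermediate
5 | 1-[(1R,2R,4R)-5-methyl-7-oxabicyclo[2.2.1]hept-5-en-2-yl]ethan-1-one | CC(=O)[C@@H]1C[C@@H]2C(C)=C[C@H]1O2 | intermediate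
6 | potassium 1-[(1R,2R,4R)-5-methyl-7-oxabicyclo[2.2.1]hept-5-en-2-yl]ethen-1-olate (not isolated) | [K+].[O-]C(=C)[C@@H]1C[C@@H]2C(C)=C[C@H]1O2 | intermediate
7 | 1-[(1R,2R,4R)-5-methyl-7-oxabicyclo[2.2.1]hept-5-en-2-yl]ethenyl trifluoromethanesulfonate | C=C(OS(=O)(=O)C(F)(F)F)[C@@H]1C[C@@H]2C(C)=C[C@H]1O2 | intermediate
8 | 1-[(1R,5S,6S)-6-hydroxy-5-[(4-methoxyphenyl)methoxy]-4-methylcyclohex-3-en-1-yl]ethenyl trifluoromethanesulfonate | C=C(OS(=O)(=O)C(F)(F)F)[C@@H]1CC=C(C)[C@H](OCc2ccc(OC)cc2)[C@H]1O | intermediate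
9 | (1S,2S,6R)-2-[(4-methoxyphenyl)methoxy]-3-methyl-6-{1-[(trifluoromethanesulfonyl)oxy]ethenyl}cyclohex-3-en-1-yl 3-methylbut-2-enoate | C=C(OS(=O)(=O)C(F)(F)F)[C@@H]1CC=C(C)[C@H](OCc2ccc(OC)cc2)[C@H]1OC(=O)C=C(C)C | intermediate
10 | 4-methylpent-3-en-1-ol | CC(C)=CCCO | starting material
11 | 4-methylpent-3-enal | CC(C)=CCC=O | intermediate
12 | (1S,2S,6S)-6-[(3S)-3-hydroxy-6-methylhepta-1,5-dien-2-yl]-2-[(4-methoxyphenyl)methoxy]-3-methylcyclohex-3-en-1-yl 3-methylbut-2-enoate | C=C([C@H](CC=C(C)C)O)[C@@H]1CC=C(C)[C@H](OCc2ccc(OC)cc2)[C@H]1OC(=O)C=C(C)C | intermediate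
13 | lithium alkoxide of 12 (not isolated) | [Li+].C=C([C@H](CC=C(C)C)[O-])[C@@H]1CC=C(C)[C@H](OCc2ccc(OC)cc2)[C@H]1OC(=O)C=C(C)C | intermediate
14 | (1S,2S,6S)-2-[(4-methoxyphenyl)methoxy]-3-methyl-6-{(3S)-6-methyl-3-[(2Z)-2-methylbut-2-enoyloxy]hepta-1,5-dien-2-yl}cyclohex-3-en-1-yl 3-methylbut-2-enoate | C=C([C@H](CC=C(C)C)OC(=O)/C(C)=C\C)[C@@H]1CC=C(C)[C@H](OCc2ccc(OC)cc2)[C@H]1OC(=O)C=C(C)C | intermediate
15 | (1S,2S,6S)-2-hydroxy-3-methyl-6-{(3S)-6-methyl-3-[(2Z)-2-methylbut-2-enoyloxy]hepta-1,5-dien-2-yl}cyclohex-3-en-1-yl 3-methylbut-2-enoate | C=C([C@H](CC=C(C)C)OC(=O)/C(C)=C\C)[C@@H]1CC=C(C)[C@H](O)[C@H]1OC(=O)C=C(C)C | intermediate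
16 | (1R,2R,3S,4S,6S)-2-hydroxy-1-methyl-4-{(3S)-6-methyl-3-[(2Z)-2-methylbut-2-enoyloxy]hepta-1,5-dien-2-yl}-7-oxabicyclo[4.1.0]heptan-3-yl 3-methylbut-2-enoate | C=C([C@H](CC=C(C)C)OC(=O)/C(C)=C\C)[C@@H]1C[C@@H]2O[C@]2(C)[C@H](O)[C@H]1OC(=O)C=C(C)C | intermediate
17 | (1S,3S,4S,6S)-1-methyl-4-{(3S)-6-methyl-3-[(2Z)-2-methylbut-2-enoyloxy]hepta-1,5-dien-2-yl}-2-oxo-7-oxabicyclo[4.1.0]heptan-3-yl 3-methylbut-2-enoate (CNP0333561.1) | C=C([C@H](CC=C(C)C)OC(=O)/C(C)=C\C)[C@@H]1C[C@@H]2O[C@]2(C)C(=O)[C@H]1OC(=O)C=C(C)C | target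

Total step count: 12. Longest linear sequence: 11 steps (steps 1–6 and 8–12; step 7 makes aldehyde 11 separately).

Steps most likely to fail

Step 5. The rhodium catalyst may engage the trisubstituted strained alkene only slowly, the bridge may open at the other bridgehead with attack on the methyl-bearing carbon, or the bicycle may undergo cycloreversion on heating. The fallback sets out from 7 and replaces the metal-catalysed opening by a base-induced β-elimination. Hydroboration with 9-BBN (THF, rt) from the exo face, boron going to the unsubstituted alkene carbon and the enol triflate being left alone, gives the B-alkyl-9-borabicyclononane F1, which NaBO3·4H2O oxidises to the exo alcohol F2. Dess–Martin oxidation gives the 7-oxanorbornanone F3. DBU (CH2Cl2, 0 °C) then enolises the only enolisable position, the methyl-bearing α-carbon, and the enolate expels the bridge oxygen to give the 6-hydroxy-2-methylcyclohexenone F4. Acylation with 3-methylbut-2-enoyl chloride and pyridine gives the enone ester F5. Luche reduction (NaBH4, CeCl3·7H2O, MeOH, −78 °C) should deliver hydride axially and give the trans allylic alcohol F6. Etherification with 4-methoxybenzyl trichloroacetimidate and La(OSO2CF3)3 (cat.) brings the sequence back to the route at 9.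

Step 8. Face selectivity at the new carbinol centre under ligand control may be poor, and aldehyde 11 may isomerise into conjugation before it couples. The fallback sets out from 9 and 11: the coupling is run without chiral ligand (CrCl2, NiCl2 cat., DMF, rt) to give the mixture of carbinol epimers F7, Dess–Martin oxidation gives the cross-conjugated enone F8, and Corey–Bakshi–Shibata reduction with (R)-2-methyl-CBS-oxazaborolidine and catecholborane (toluene, −78 °C; the alkenyl group acts as the large substituent) returns to the route at 12.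

Step 1. The copper-bound imide may alkylate the electron-rich furan at C2 by conjugate addition instead of undergoing cycloaddition, the 6-methyl regioisomer or the exo adduct may form in larger amounts, and cycloreversion during isolation may lower the enantiomeric purity. The fallback sets out from 1 and moves stereocontrol to an enzymatic resolution. Cycloaddition with methyl acrylate promoted by ZnI2 (neat, rt) gives, after separation from the exo isomer, the racemic endo methyl ester F9. Kinetic resolution by a hydrolase (pig liver esterase or a lipase, phosphate buffer pH 7) gives the (1R,2R,4R) carboxylic acid F10; if the enzyme prefers the other enantiomer, the recovered ester is saponified with LiOH at 0 °C instead. Coupling of F10 with MeNH(OMe)·HCl (EDC·HCl, N-methylmorpholine, CH2Cl2) returns to the route at 4.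

Further compounds
F1 | step 5 | 1-[6-exo-(9-borabicyclo[3.3.1]nonan-9-yl)-5-endo-methyl-7-oxabicyclo[2.2.1]heptan-2-endo-yl]ethenyl trifluoromethanesulfonate (absolute series of 7; not isolated) | C=C(OS(=O)(=O)C(F)(F)F)[C@@H]1C[C@@H]2[C@H](C)[C@@H](B3C4CCCC3CCC4)[C@H]1O2
F2 | step 5 | 1-[(1S,2R,4R,5R,6R)-6-hydroxy-5-methyl-7-oxabicyclo[2.2.1]heptan-2-yl]ethenyl trifluoromethanesulfonate (6-exo-hydroxy, 5-endo-methyl) | C=C(OS(=O)(=O)C(F)(F)F)[C@@H]1C[C@@H]2[C@H](C)[C@@H](O)[C@H]1O2
F3 | step 5 | 1-[(1S,2R,4R,5S)-5-methyl-6-oxo-7-oxabicyclo[2.2.1]heptan-2-yl]ethenyl trifluoromethanesulfonate | C=C(OS(=O)(=O)C(F)(F)F)[C@@H]1C[C@@H]2[C@H](C)C(=O)[C@H]1O2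
F4 | step 5 | 1-[(1R,6S)-6-hydroxy-4-methyl-5-oxocyclohex-3-en-1-yl]ethenyl trifluoromethanesulfonate | C=C(OS(=O)(=O)C(F)(F)F)[C@@H]1CC=C(C)C(=O)[C@H]1O
F5 | step 5 | (1S,6R)-3-methyl-2-oxo-6-{1-[(trifluoromethanesulfonyl)oxy]ethenyl}cyclohex-3-en-1-yl 3-methylbut-2-enoate | C=C(OS(=O)(=O)C(F)(F)F)[C@@H]1CC=C(C)C(=O)[C@H]1OC(=O)C=C(C)C
F6 | step 5 | (1S,2S,6R)-2-hydroxy-3-methyl-6-{1-[(trifluoromethanesulfonyl)oxy]ethenyl}cyclohex-3-en-1-yl 3-methylbut-2-enoate | C=C(OS(=O)(=O)C(F)(F)F)[C@@H]1CC=C(C)[C@H](O)[C@H]1OC(=O)C=C(C)C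
F7 | step 8 | (1S,2S,6S)-6-[(3RS)-3-hydroxy-6-methylhepta-1,5-dien-2-yl]-2-[(4-methoxyphenyl)methoxy]-3-methylcyclohex-3-en-1-yl 3-methylbut-2-enoate (mixture of the two side-chain carbinol epimers) | C=C(C(O)CC=C(C)C)[C@@H]1CC=C(C)[C@H](OCc2ccc(OC)cc2)[C@H]1OC(=O)C=C(C)C
F8 | step 8 | (1S,2S,6S)-2-[(4-methoxyphenyl)methoxy]-3-methyl-6-(6-methyl-3-oxohepta-1,5-dien-2-yl)cyclohex-3-en-1-yl 3-methylbut-2-enoate | C=C(C(=O)CC=C(C)C)[C@@H]1CC=C(C)[C@H](OCc2ccc(OC)cc2)[C@H]1OC(=O)C=C(C)C
F9 | step 1 | methyl rac-(1R,2R,4R)-5-methyl-7-oxabicyclo[2.2.1]hept-5-ene-2-carboxylate (racemic endo ester; one enantiomer drawn) | COC(=O)[C@@H]1C[C@@H]2C(C)=C[C@H]1O2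
F10 | step 1 | (1R,2R,4R)-5-methyl-7-oxabicyclo[2.2.1]hept-5-ene-2-carboxylic acid | OC(=O)[C@@H]1C[C@@H]2C(C)=C[C@H]1O2
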